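**Retrosynthetic overview**

1. Numbering: ring A = C1(=CH2)–C2–C3–C4(O5)–C16(Me2)–C15; THF ring = O5–C4–C16–C15–C6; ring B = C6–C7–C8–C13–C14–C15; ring C = C8(Me)–C9(Br)–C10–C11–C12(Me,OH)–C13. End game: C1=CH2 from a C1 ketone (Wittig), the C12 carbinol from a C12 ketone (equatorial MeMgBr), C2–C3 from an enone; this leads back to tetracyclic enone-ketone 27.
2. Key disconnection: C6–C15 and O5–C4 of 27 are cut together to keto aldehyde 24. Enabling feature: in ring A, C15 is α′ and C4 is γ to a C1 carbonyl through C2=C3, and the C16 CMe2 carbon between them has no hydrogen. A C4 carbonate therefore gives a C2–C3–C4 allylpalladium unit beside a C15 enolate, and the C6=O5 aldehyde adds across C15 and C4 (formal [3+2]), closing ring B and the THF ring in one operation.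
3. 24 comes from a Michael union (C14–C15) of ring A enone carbonate 20 (C4 set by a CBS reduction) with ring C exo-methylene ketone 16.
4. 16 comes from keto ester 13, made by an enantiospecific bromonium-initiated cation–enol cyclization (C8–C13) of bromohydrin 11; its two stereocentres come from one Shi epoxidation, its chain from but-3-yn-1-ol and a dioxinone (masked acetoacetate).
5. Order of ring formation: ring C (step 8), then ring B and the THF ring together (step 17); ring A is carried in from 6,6-dimethylcyclohex-2-en-1-one. C15, C6 and C12 are set by substrate control.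

Key step: step 17

Remark: the target SMILES is taken as the absolute configuration. The CBS sense in step 11 assumes the quaternary α-carbon acts as the large group. C15 of 22–24 is an epimer mixture that is erased by enolization in step 17.

**Route**

Step 1
Reactants: 1 but-3-yn-1-ol
Product: 2 tert-butyl(but-3-yn-1-yloxy)diphenylsilane
Conditions: TBDPSCl, imidazole, DMF, 0 °C to rt
Reagents that add atoms: tert-butyl(chloro)diphenylsilane, CC(C)(C)[Si](Cl)(c1ccccc1)c1ccccc1
Why: Imidazole-mediated silylation protects the primary alcohol with a group that should survive SnCl4, LiAlH4 and lithium enolates until step 15.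

Step 2
Reactants: 2 tert-butyl(but-3-yn-1-yloxy)diphenylsilane
Product: 4 (2E)-5-{[tert-butyl(diphenyl)silyl]oxy}-3-methylpent-2-en-1-ol, via alkenyldimethylalane 3 (not isolated)
Conditions: AlMe3, Cp2ZrCl2 (20 mol %), CH2Cl2, 0 °C to rt; then n-BuLi, (CH2O)n, THF, −78 °C to rt
Reagents that add atoms: trimethylaluminium, C[Al](C)C; formaldehyde (from paraformaldehyde), C=O
Why: Negishi zirconium-catalysed carboalumination adds methyl and aluminium syn across the terminal alkyne, and the derived alanate is hydroxymethylated with retention, which fixes the E trisubstituted alkene that later defines the relative configuration at C8.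

Step 3
Reactants: 4 (2E)-5-{[tert-butyl(diphenyl)silyl]oxy}-3-methylpent-2-en-1-ol
Product: 5 {[(3E)-5-bromo-3-methylpent-3-en-1-yl]oxy}(tert-butyl)diphenylsilane
Conditions: CBr4, PPh3, CH2Cl2, 0 °C
Reagents that add atoms: tetrabromomethane, BrC(Br)(Br)Br
Why: Appel bromination converts the primary allylic alcohol into the bromide by SN2 displacement of the oxyphosphonium group without changing the alkene geometry.

Step 4
Reactants: 5 {[(3E)-5-bromo-3-methylpent-3-en-1-yl]oxy}(tert-butyl)diphenylsilane; 6 2,2,6-trimethyl-4H-1,3-dioxin-4-one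
Product: 8 6-[(3E)-6-{[tert-butyl(diphenyl)silyl]oxy}-4-methylhex-3-en-1-yl]-2,2-dimethyl-4H-1,3-dioxin-4-one, via lithium dienolate 7 (not isolated)
Conditions: LiN(i-Pr)2, THF, −78 °C; then 5, DMPU, −78 to −20 °C
Reagents that add atoms: none
Why: γ-Alkylation of the extended dienolate of the dioxinone by the allylic bromide (SN2) builds the chain, and the dioxinone keeps the β-dicarbonyl unit inert to the oxidant of step 5.

Step 5
Reactants: 8 6-[(3E)-6-{[tert-butyl(diphenyl)silyl]oxy}-4-methylhex-3-en-1-yl]-2,2-dimethyl-4H-1,3-dioxin-4-one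
Product: 9 6-(2-{(2R,3R)-3-[2-{[tert-butyl(diphenyl)silyl]oxy}ethyl]-3-methyloxiran-2-yl}ethyl)-2,2-dimethyl-4H-1,3-dioxin-4-one
Conditions: D-fructose-derived Shi ketone (30 mol %), Oxone (KHSO5), K2CO3, Bu4NHSO4, MeCN/CH2(OMe)2/aq. buffer pH 10.5, 0 °C
Reagents that add atoms: potassium peroxymonosulfate (Oxone), [K+].[O-]S(=O)(=O)OO
Why: Shi asymmetric epoxidation by the chiral dioxirane (spiro transition state) should attack only the electron-rich trisubstituted alkene and give the (2R,3R)-epoxide, the single reagent-controlled stereochemical event of this branch.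

Step 6
Reactants: 9 6-(2-{(2R,3R)-3-[2-{[tert-butyl(diphenyl)silyl]oxy}ethyl]-3-methyloxiran-2-yl}ethyl)-2,2-dimethyl-4H-1,3-dioxin-4-one
Product: 10 methyl 5-{(2R,3R)-3-[2-{[tert-butyl(diphenyl)silyl]oxy}ethyl]-3-methyloxiran-2-yl}-3-oxopentanoate
Conditions: MeOH (10 equiv), toluene, 110 °C, short reaction time
Reagents that add atoms: methanol, CO
Why: Thermal retro-[4+2] fragmentation of the dioxinone to an acylketene and its capture by methanol releases the methyl β-keto ester under neutral conditions that should leave the epoxide untouched.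

Step 7
Reactants: 10 methyl 5-{(2R,3R)-3-[2-{[tert-butyl(diphenyl)silyl]oxy}ethyl]-3-methyloxiran-2-yl}-3-oxopentanoate
Product: 11 methyl (6S,7R)-6-bromo-9-{[tert-butyl(diphenyl)silyl]oxy}-7-hydroxy-7-methyl-3-oxononanoate
Conditions: Li2NiBr4, THF, 0 °C to rt; then pH 7 buffer
Reagents that add atoms: dilithium tetrabromonickelate, [Li+].[Li+].Br[Ni-2](Br)(Br)Br
Why: SN2 opening of the epoxide by soft bromide at the less substituted carbon C9 with inversion should give the anti bromohydrin (secondary bromide, tertiary alcohol), the formal anti Br–OH adduct of the E alkene in enantiopure form.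

Step 8
Reactants: 11 methyl (6S,7R)-6-bromo-9-{[tert-butyl(diphenyl)silyl]oxy}-7-hydroxy-7-methyl-3-oxononanoate
Product: 13 methyl (1S,5S,6S)-5-bromo-6-[2-{[tert-butyl(diphenyl)silyl]oxy}ethyl]-6-methyl-2-oxocyclohexane-1-carboxylate, via bromonium ion 12 (not isolated)
Conditions: SnCl4 (2.5 equiv), CH2Cl2, −78 to −20 °C
Reagents that add atoms: none
Why: Ionization of the tertiary alcohol by SnCl4 with neighbouring-group participation of bromine gives the enantiopure bromonium ion, which the tin-chelated keto ester enol opens at C8 through a chair cation–olefin (enol) cyclization, so that C9 is carried over unchanged, C8 is set by anti opening and the C13 ester ends equatorial by enolization.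

Step 9
Reactants: 13 methyl (1S,5S,6S)-5-bromo-6-[2-{[tert-butyl(diphenyl)silyl]oxy}ethyl]-6-methyl-2-oxocyclohexane-1-carboxylate
Product: 15 (3S,4S)-4-bromo-3-[2-{[tert-butyl(diphenyl)silyl]oxy}ethyl]-3-methyl-2-methylidenecyclohexan-1-ol (C1 epimers), via sodium enolate 14 (not isolated)
Conditions: NaH, THF, 0 °C; then LiAlH4, 0 °C to rt
Reagents that add atoms: none
Why: Hydride reduction of the β-keto ester enolate (the enolate shields the ketone, the ester is reduced and eliminated to the α-methylene ketone, which is reduced 1,2) is the established route from cyclic β-keto esters to 2-methylidenecycloalkanols; the carbinol centre is not controlled because it is oxidized in step 10.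

Step 10
Reactants: 15 (3S,4S)-4-bromo-3-[2-{[tert-butyl(diphenyl)silyl]oxy}ethyl]-3-methyl-2-methylidenecyclohexan-1-ol
Product: 16 (3S,4S)-4-bromo-3-[2-{[tert-butyl(diphenyl)silyl]oxy}ethyl]-3-methyl-2-methylidenecyclohexan-1-one
Conditions: Dess–Martin periodinane, CH2Cl2, rt
Reagents that add atoms: none
Why: Dess–Martin oxidation of the allylic alcohol gives the exo-methylene ketone, whose dimerization should be retarded by the adjacent quaternary carbon C8.

Step 11
Reactants: 17 6,6-dimethylcyclohex-2-en-1-one
Product: 18 (1S)-6,6-dimethylcyclohex-2-en-1-ol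
Conditions: (R)-2-methyl-CBS-oxazaborolidine (10 mol %), catecholborane, toluene, −78 °C
Reagents that add atoms: none
Why: CBS reduction (1,2-hydride delivery within the oxazaborolidine–borane–ketone complex, the quaternary α-carbon as the large group) should give the (S)-allylic alcohol, the stereocentre that becomes C4.

Step 12
Reactants: 18 (1S)-6,6-dimethylcyclohex-2-en-1-ol
Product: 19 tert-butyl [(1S)-6,6-dimethylcyclohex-2-en-1-yl] carbonate
Conditions: n-BuLi, THF, −78 °C; then Boc2O, −78 °C to rt
Reagents that add atoms: di-tert-butyl dicarbonate, CC(C)(C)OC(=O)OC(=O)OC(C)(C)C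
Why: O-Acylation of the lithium alkoxide gives the allylic tert-butyl carbonate, the leaving group of the key step, without touching the stereocentre.

Step 13
Reactants: 19 tert-butyl [(1S)-6,6-dimethylcyclohex-2-en-1-yl] carbonate
Product: 20 tert-butyl [(1S)-6,6-dimethyl-4-oxocyclohex-2-en-1-yl] carbonate
Conditions: Rh2(cap)4 (dirhodium tetracaprolactamate, 1 mol %), t-BuOOH (70% aq., 5 equiv), K2CO3, CH2Cl2, rt
Reagents that add atoms: tert-butyl hydroperoxide, CC(C)(C)OO
Why: Dirhodium-caprolactamate-catalysed allylic oxidation (tert-butylperoxyl radical chain) oxidizes the only allylic CH2 to the enone carbonyl, the carbinol C–H being deactivated by the carbonate and shielded by the CMe2 group.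

Step 14
Reactants: 20 tert-butyl [(1S)-6,6-dimethyl-4-oxocyclohex-2-en-1-yl] carbonate; 16 (3S,4S)-4-bromo-3-[2-{[tert-butyl(diphenyl)silyl]oxy}ethyl]-3-methyl-2-methylidenecyclohexan-1-one
Product: 22 tert-butyl [(1S)-5-({(1S,2S,3S)-3-bromo-2-[2-{[tert-butyl(diphenyl)silyl]oxy}ethyl]-2-methyl-6-oxocyclohexyl}methyl)-6,6-dimethyl-4-oxocyclohex-2-en-1-yl] carbonate (C5 epimers), via lithium dienolate 21 (not isolated)
Conditions: LiN(i-Pr)2, THF, −78 °C; then 16, −78 °C; AcOH
Reagents that add atoms: none
Why: Michael addition of the kinetic α′-enolate of the enone to the unhindered CH2 terminus of the exo-methylene ketone forms C14–C15; C13 is set on protonation and equilibration to the all-equatorial ring C, and C15 is left as an epimer mixture.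

Step 15
Reactants: 22 tert-butyl [(1S)-5-({(1S,2S,3S)-3-bromo-2-[2-{[tert-butyl(diphenyl)silyl]oxy}ethyl]-2-methyl-6-oxocyclohexyl}methyl)-6,6-dimethyl-4-oxocyclohex-2-en-1-yl] carbonate
Product: 23 tert-butyl [(1S)-5-{[(1S,2S,3S)-3-bromo-2-(2-hydroxyethyl)-2-methyl-6-oxocyclohexyl]methyl}-6,6-dimethyl-4-oxocyclohex-2-en-1-yl] carbonate
Conditions: HF·pyridine, pyridine, THF, 0 °C to rt
Reagents that add atoms: none
Why: Fluoride-induced desilylation (Si–F bond formation) frees the primary alcohol under buffered conditions that should leave the carbonate, the bromide and both ketones intact.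

Step 16
Reactants: 23 tert-butyl [(1S)-5-{[(1S,2S,3S)-3-bromo-2-(2-hydroxyethyl)-2-methyl-6-oxocyclohexyl]methyl}-6,6-dimethyl-4-oxocyclohex-2-en-1-yl] carbonate
Product: 24 tert-butyl [(1S)-5-{[(1S,2S,3S)-3-bromo-2-methyl-6-oxo-2-(2-oxoethyl)cyclohexyl]methyl}-6,6-dimethyl-4-oxocyclohex-2-en-1-yl] carbonate
Conditions: Dess–Martin periodinane, CH2Cl2, 0 °C to rt
Reagents that add atoms: none
Why: Dess–Martin oxidation gives the aldehyde under non-basic conditions, so that no aldol chemistry starts before the catalyst is added.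

Step 17
Reactants: 24 tert-butyl [(1S)-5-{[(1S,2S,3S)-3-bromo-2-methyl-6-oxo-2-(2-oxoethyl)cyclohexyl]methyl}-6,6-dimethyl-4-oxocyclohex-2-en-1-yl] carbonate
Product: 27 tetracyclic C1-enone C12-ketone, via allylpalladium dienolate zwitterion 25 (not isolated), via allylpalladium aldolate 26 (not isolated)
Conditions: Pd2(dba)3·CHCl3 (5 mol %), PPh3 (30 mol %), THF (0.01 M), 50 °C
Reagents that add atoms: none
Why: Proposed new method: zerovalent palladium ionizes the C4 carbonate with inversion to an η3-allyl complex (C2–C3–C4) whose positive charge acidifies the C15–H beside the C1 carbonyl, so the tert-butoxide released on decarboxylation gives the palladium-bound oxidopentadienyl zwitterion, whose enolate carbon C15 adds to the tethered aldehyde and whose new alkoxide O5 then attacks the allyl terminus C4 anti to the metal, a formal [3+2] addition of C6=O5 across C15 and C4. The closest known reactions are the palladium-catalysed formal [3+2] cycloaddition of vinylcyclopropane-derived allylpalladium zwitterions with aldehydes and the intramolecular Tsuji–Trost O-allylation. Ring B closes by a 6-(enolexo)-exo-trig aldol addition through a chair with the C16 quaternary carbon equatorial and the C1 carbonyl axial, and the THF ring closes by 5-exo attack of O5 on the allyl terminus. C4 keeps the configuration of the carbonate (double inversion); C15 must bond to C6 on that same face because both new bonds span one face of ring A, which with the (S)-carbonate is the face that the chair prefers; C6 follows because only the chair that turns O5 into the sector between C16 and C1 lets O5 reach C4, which places C7 endo and H6 towards the gem-dimethyl bridge. The step needs enolization at C15 in preference to the C12 ketone and aldehyde α-positions and O-attack at C4 instead of C2: the first is secured by the cationic allyl unit and by the reversibility of all other aldol modes, which the allyl unit cannot drain, the second by the position of C4 distal to the carbonyl and the strain of the alternative bridged ketone; C16 carries no hydrogen, so the allyl complex cannot collapse to a diene or aromatize.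

Step 18
Reactants: 27 tetracyclic C1-enone C12-ketone
Product: 28 C1 triethylsilyl enol ether of the tetracyclic C12 ketone
Conditions: RhCl(PPh3)3 (2 mol %), Et3SiH (1.2 equiv), THF, 50 °C
Reagents that add atoms: triethylsilane, CC[SiH](CC)CC
Why: Rhodium-catalysed 1,4-hydrosilylation of the enone saturates C2–C3 and leaves C1 as a silyl enol ether, which masks this carbonyl while the saturated C12 ketone, slower towards a monohydrosilane, stays free.

Step 19
Reactants: 28 C1 triethylsilyl enol ether of the tetracyclic C12 ketone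
Product: 30 tetracyclic C1 ketone C12 tertiary alcohol, via bromomagnesium alkoxide 29 (not isolated)
Conditions: MeMgBr, CeCl3, THF, −78 °C; then 1 M HCl, 0 °C
Reagents that add atoms: methylmagnesium bromide, C[Mg]Br
Why: Cerium-assisted Grignard 1,2-addition should occur from the equatorial side of the C12 ketone because the axial path is blocked by the syn-axial C8 methyl group, giving the axial tertiary alcohol, and the acidic work-up hydrolyses the silyl enol ether to the C1 ketone.

Step 20
Reactants: 30 tetracyclic C1 ketone C12 tertiary alcohol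
Product: 31 target compound CNP0412361.2
Conditions: Ph3PCH3Br, KOt-Bu, toluene, 90 °C
Reagents that add atoms: methyltriphenylphosphonium bromide, C[P+](c1ccccc1)(c1ccccc1)c1ccccc1.[Br-]
Why: Wittig methylenation of the hindered C1 ketone with excess ylide gives the exocyclic alkene; the tertiary alkoxide and the equatorial bromide (no antiperiplanar hydrogen for E2) are expected to tolerate the reagent.

**Compound list**

1 | but-3-yn-1-ol | C#CCCO | starting material
2 | tert-butyl(but-3-yn-1-yloxy)diphenylsilane | C#CCCO[Si](c1ccccc1)(c1ccccc1)C(C)(C)C | intermediate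
3 | [(1E)-4-{[tert-butyl(diphenyl)silyl]oxy}-2-methylbut-1-en-1-yl](dimethyl)alane | C/C(=C\[Al](C)C)CCO[Si](c1ccccc1)(c1ccccc1)C(C)(C)C | intermediate (not isolated)
4 | (2E)-5-{[tert-butyl(diphenyl)silyl]oxy}-3-methylpent-2-en-1-ol | C/C(=C\CO)CCO[Si](c1ccccc1)(c1ccccc1)C(C)(C)C | intermediate
5 | {[(3E)-5-bromo-3-methylpent-3-en-1-yl]oxy}(tert-butyl)diphenylsilane | C/C(=C\CBr)CCO[Si](c1ccccc1)(c1ccccc1)C(C)(C)C | intermediate
6 | 2,2,6-trimethyl-4H-1,3-dioxin-4-one | CC1=CC(=O)OC(C)(C)O1 | starting material
7 | lithium dienolate of 6 (lithium 2,2-dimethyl-6-methylidene-6H-1,3-dioxin-4-olate) | C=C1C=C(O[Li])OC(C)(C)O1 | intermediate (not isolated)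
8 | 6-[(3E)-6-{[tert-butyl(diphenyl)silyl]oxy}-4-methylhex-3-en-1-yl]-2,2-dimethyl-4H-1,3-dioxin-4-one | CC1(C)OC(=O)C=C(CC/C=C(\C)CCO[Si](c2ccccc2)(c2ccccc2)C(C)(C)C)O1 | intermediate
9 | 6-(2-{(2R,3R)-3-[2-{[tert-butyl(diphenyl)silyl]oxy}ethyl]-3-methyloxiran-2-yl}ethyl)-2,2-dimethyl-4H-1,3-dioxin-4-one | CC1(C)OC(=O)C=C(CC[C@H]2O[C@]2(C)CCO[Si](c3ccccc3)(c3ccccc3)C(C)(C)C)O1 | intermediate
10 | methyl 5-{(2R,3R)-3-[2-{[tert-butyl(diphenyl)silyl]oxy}ethyl]-3-methyloxiran-2-yl}-3-oxopentanoate | COC(=O)CC(=O)CC[C@H]1O[C@]1(C)CCO[Si](c1ccccc1)(c1ccccc1)C(C)(C)C | intermediate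
11 | methyl (6S,7R)-6-bromo-9-{[tert-butyl(diphenyl)silyl]oxy}-7-hydroxy-7-methyl-3-oxononanoate | COC(=O)CC(=O)CC[C@H](Br)[C@](C)(O)CCO[Si](c1ccccc1)(c1ccccc1)C(C)(C)C | intermediate
12 | bromonium ion bridging C8 and C9 of 11 (E-type; bromine on the face opposite to the epoxide oxygen of 10) | COC(=O)CC(=O)CC[C@@H]1[Br+][C@@]1(C)CCO[Si](c1ccccc1)(c1ccccc1)C(C)(C)C | intermediate (not isolated)
13 | methyl (1S,5S,6S)-5-bromo-6-[2-{[tert-butyl(diphenyl)silyl]oxy}ethyl]-6-methyl-2-oxocyclohexane-1-carboxylate | COC(=O)[C@@H]1C(=O)CC[C@H](Br)[C@@]1(C)CCO[Si](c1ccccc1)(c1ccccc1)C(C)(C)C | intermediate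
14 | sodium enolate of 13 | [Na+].COC(=O)C1=C([O-])CC[C@H](Br)[C@@]1(C)CCO[Si](c1ccccc1)(c1ccccc1)C(C)(C)C | intermediate (not isolated)
15 | (3S,4S)-4-bromo-3-[2-{[tert-butyl(diphenyl)silyl]oxy}ethyl]-3-methyl-2-methylidenecyclohexan-1-ol (C1 epimers) | OC1CC[C@H](Br)[C@@](C)(CCO[Si](c2ccccc2)(c2ccccc2)C(C)(C)C)C1=C | intermediate
16 | (3S,4S)-4-bromo-3-[2-{[tert-butyl(diphenyl)silyl]oxy}ethyl]-3-methyl-2-methylidenecyclohexan-1-one | O=C1CC[C@H](Br)[C@@](C)(CCO[Si](c2ccccc2)(c2ccccc2)C(C)(C)C)C1=C | intermediate
17 | 6,6-dimethylcyclohex-2-en-1-one | O=C1C=CCCC1(C)C | starting material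
18 | (1S)-6,6-dimethylcyclohex-2-en-1-ol | O[C@H]1C=CCCC1(C)C | intermediate
19 | tert-butyl [(1S)-6,6-dimethylcyclohex-2-en-1-yl] carbonate | CC(C)(C)OC(=O)O[C@H]1C=CCCC1(C)C | intermediate
20 | tert-butyl [(1S)-6,6-dimethyl-4-oxocyclohex-2-en-1-yl] carbonate | CC(C)(C)OC(=O)O[C@H]1C=CC(=O)CC1(C)C | intermediate
21 | lithium cross-conjugated dienolate of 20 (C15=C1–OLi) | [Li]OC1=CC(C)(C)[C@@H](OC(=O)OC(C)(C)C)C=C1 | intermediate (not isolated)
22 | tert-butyl [(1S)-5-({(1S,2S,3S)-3-bromo-2-[2-{[tert-butyl(diphenyl)silyl]oxy}ethyl]-2-methyl-6-oxocyclohexyl}methyl)-6,6-dimethyl-4-oxocyclohex-2-en-1-yl] carbonate (C5 epimers) | CC(C)(C)[Si](c1ccccc1)(c1ccccc1)OCC[C@]1(C)[C@@H](Br)CCC(=O)[C@H]1CC2C(=O)C=C[C@H](OC(=O)OC(C)(C)C)C2(C)C | intermediate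
23 | tert-butyl [(1S)-5-{[(1S,2S,3S)-3-bromo-2-(2-hydroxyethyl)-2-methyl-6-oxocyclohexyl]methyl}-6,6-dimethyl-4-oxocyclohex-2-en-1-yl] carbonate (C5 epimers) | OCC[C@]1(C)[C@@H](Br)CCC(=O)[C@H]1CC2C(=O)C=C[C@H](OC(=O)OC(C)(C)C)C2(C)C | intermediate
24 | tert-butyl [(1S)-5-{[(1S,2S,3S)-3-bromo-2-methyl-6-oxo-2-(2-oxoethyl)cyclohexyl]methyl}-6,6-dimethyl-4-oxocyclohex-2-en-1-yl] carbonate (C5 epimers) | O=CC[C@]1(C)[C@@H](Br)CCC(=O)[C@H]1CC2C(=O)C=C[C@H](OC(=O)OC(C)(C)C)C2(C)C | intermediate
25 | allylpalladium dienolate zwitterion from 24 (drawn as the σ-allyl form at C4; the C2–C3–C4 unit is η3-bound to Pd(PPh3)2 on the face opposite to the departed carbonate) | O=CC[C@]1(C)[C@@H](Br)CCC(=O)[C@H]1CC2=C([O-])C=C[C@@H]([Pd+](P(c3ccccc3)(c3ccccc3)c3ccccc3)P(c3ccccc3)(c3ccccc3)c3ccccc3)C2(C)C | intermediate (not isolated)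
26 | allylpalladium aldolate (ring B closed; C6 alkoxide; drawn as the σ-allyl form at C4) | [O-][C@@H]1C[C@]2(C)[C@@H](Br)CCC(=O)[C@H]2C[C@]13C(=O)C=C[C@@H]([Pd+](P(c4ccccc4)(c4ccccc4)c4ccccc4)P(c4ccccc4)(c4ccccc4)c4ccccc4)C3(C)C | intermediate (not isolated)
27 | tetracyclic C1-enone C12-ketone: C1 ketone conjugated to C2=C3, O5 bridging C4 and C6 (H6 towards the CMe2 bridge), rings B and C trans-fused, C9 bromide equatorial, C12 ketone | O=C1C=C[C@@H]2O[C@@H]3C[C@]4(C)[C@@H](Br)CCC(=O)[C@H]4C[C@]13C2(C)C | intermediate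
28 | C1 triethylsilyl enol ether (C1=C2) of the tetracyclic C12 ketone | CC[Si](CC)(CC)OC1=CC[C@@H]2O[C@@H]3C[C@]4(C)[C@@H](Br)CCC(=O)[C@H]4C[C@]13C2(C)C | intermediate
29 | bromomagnesium C12 alkoxide of the C1 triethylsilyl enol ether (C12 methyl equatorial, oxygen axial) | CC[Si](CC)(CC)OC1=CC[C@@H]2O[C@@H]3C[C@]4(C)[C@@H](Br)CC[C@@](C)(O[Mg]Br)[C@H]4C[C@]13C2(C)C | intermediate (not isolated)
30 | tetracyclic C1 ketone with the C12 tertiary alcohol (axial OH, cis to the C8 methyl) | O=C1CC[C@@H]2O[C@@H]3C[C@]4(C)[C@@H](Br)CC[C@@](C)(O)[C@H]4C[C@]13C2(C)C | intermediate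
31 | CNP0412361.2 (C1 exocyclic methylene, C9 bromide, C12 tertiary alcohol, O5 bridge C4–C6) | C=C1CC[C@@H]2O[C@@H]3C[C@]4(C)[C@@H](Br)CC[C@@](C)(O)[C@H]4C[C@]13C2(C)C | target

**Step count and risks**

Total: 20 steps. Longest linear sequence: 17 steps (steps 1–10 and 14–20); the ring A branch has 3 steps (11–13).

Steps most likely to fail:

1. Step 17 (proposed new method). The ionization at the neopentyl-type allylic carbon may be slow, so that unselective base-mediated aldol chemistry of the tricarbonyl compound runs ahead of it. The zwitterion may also close C15–C4 to a bicyclo[3.1.0]hexenone, or the allyl unit may be intercepted by tert-butoxide. Fallback (known chemistry; sets out from 24 and returns at 27): the two bond formations are uncoupled. Keto aldehyde 24 is equilibrated with KOt-Bu (0.1 equiv) in t-BuOH/THF at −20 °C, a reversible intramolecular aldol addition under thermodynamic control in which the ring B chair with C16 equatorial and a hydrogen-bonded equatorial C6 hydroxyl is expected to accumulate. This gives the isolated β-hydroxy ketone tert-butyl carbonate F1. F1 is then closed by a separate intramolecular Tsuji–Trost O-allylation (Pd(PPh3)4, THF, 50 °C; ionization with inversion, attack of the C6 oxygen anti to palladium) to give 27.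

2. Step 8. The enol may alkylate on oxygen instead of carbon, the bromonium ion may lose a proton to an allylic bromide, or enantiopurity may erode through bromonium transfer between molecules. Fallback (sets out from 8 and returns at 13): the bromohydrin is replaced by a catalyst-controlled bromocyclization of the achiral alkene. Alkene dioxinone 8 is heated with MeOH in toluene (110 °C) to give methyl (6E)-9-{[tert-butyl(diphenyl)silyl]oxy}-7-methyl-3-oxonon-6-enoate F2. F2 is cyclized with 1,3-dibromo-5,5-dimethylhydantoin and a chiral BINOL-derived thiophosphoramide Lewis-base catalyst (toluene, −40 °C; enantioselective bromonium transfer, chair cyclization terminated by the enol), the catalyst antipode being chosen for the (5S)-bromide, to give 13.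

3. Step 7. Bromide may attack the tertiary carbon C8 (borderline SN1 opening), or the Lewis-acidic medium may rearrange the epoxide to a ketone. Fallback (sets out from 10 and returns at 13): the opposite regiochemistry is used on purpose. Epoxide 10 is opened with aqueous HBr (Et2O, −20 °C; attack at the tertiary carbon with inversion) to give the tertiary bromide methyl (6R,7S)-7-bromo-9-{[tert-butyl(diphenyl)silyl]oxy}-6-hydroxy-7-methyl-3-oxononanoate F3. Its secondary hydroxyl is converted with Tf2O and 2,6-di-tert-butyl-4-methylpyridine (CH2Cl2, −78 °C) into the secondary triflate F4, which is not isolated. The anti bromine displaces the triflate with inversion at C9 and gives the same bromonium ion 12, which cyclizes as in step 8 to 13.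

Further compounds

F1 | step 17 | β-hydroxy ketone tert-butyl carbonate (ring B closed, free C6 hydroxyl, C4 carbonate retained) | O[C@@H]1C[C@]2(C)[C@@H](Br)CCC(=O)[C@H]2C[C@]13C(=O)C=C[C@H](OC(=O)OC(C)(C)C)C3(C)C
F2 | step 8 | methyl (6E)-9-{[tert-butyl(diphenyl)silyl]oxy}-7-methyl-3-oxonon-6-enoate | COC(=O)CC(=O)CC/C=C(\C)CCO[Si](c1ccccc1)(c1ccccc1)C(C)(C)C
F3 | step 7 | methyl (6R,7S)-7-bromo-9-{[tert-butyl(diphenyl)silyl]oxy}-6-hydroxy-7-methyl-3-oxononanoate | COC(=O)CC(=O)CC[C@@H](O)[C@@](C)(Br)CCO[Si](c1ccccc1)(c1ccccc1)C(C)(C)C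
F4 | step 7 | methyl (6R,7S)-7-bromo-9-{[tert-butyl(diphenyl)silyl]oxy}-7-methyl-3-oxo-6-{[(trifluoromethyl)sulfonyl]oxy}nonanoate | COC(=O)CC(=O)CC[C@@H](OS(=O)(=O)C(F)(F)F)[C@@](C)(Br)CCO[Si](c1ccccc1)(c1ccccc1)C(C)(C)C
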